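## Analysis of the target

The target is a diaryl ether cyclophane. Ring A carries the ether oxygen on C1A, a hydroxyl on C3A and the chain on C5A. Ring B carries the ether oxygen on C1B, hydroxyls on C2B and C4B and the chain on C6B. The chain is fourteen methylenes, C1 (on C5A) to C14 (on C6B), so the macrocycle has 20 members (C1A, C6A, C5A, C1–C14, C6B, C1B and the oxygen). There is no stereocentre, so any chirality that appears on the way may be racemic. Ring B is a 1,2,4-trioxygenated benzene and is easily oxidised once its hydroxyls are free, so the phenols should stay masked until the last step. The ether carbon C1B lies between the chain and an oxygen substituent, which makes the diaryl ether bond hindered. The main difficulty is that the fourteen methylenes offer no functional group on which a 20-membered ring could be closed, so any handle has to be brought in and removed without trace. The strategy rests on this blank chain: C2 is made the α-carbon of an ester and C3–C5 an allyl unit. The ring is first closed through an ester oxygen on C5, C2–C3 is then formed inside that ring by a [3,3] shift, and the leftover carboxyl on C2 and the C4=C5 alkene are erased afterwards.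

## Retrosynthetic reasoning

**23 to 22.** The three O–CH3 bonds are cut last in the forward sense. All three phenols are carried as methyl ethers, so one exhaustive cleavage unveils them and the oxidation-prone ring B is exposed only at the end. The diaryl ether has no sp3 C–O bond and should survive.

**22 to 21 and 20.** A carboxyl is placed back on C2. The C2–carboxyl bond is the price of making C2 an ester α-carbon. It is removed through the redox-active ester 21 by radical decarboxylation, which also erases the C2 stereocentre.

**20 to 19.** The C4=C5 double bond is reintroduced. It is the footprint of the allyl unit, and hydrogenation removes it together with any question of its geometry.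

**19 to 16 (key disconnection).** Acid 19 has a carboxyl on C2 and an alkene at C4=C5, the retron of an ester enolate Claisen rearrangement. Cutting C2–C3 and reconnecting the carboxyl oxygen to C5 gives allylic macrolactone 16, a ring of the same size. A C–C macrocyclisation on an unactivated chain is thereby replaced by a ring transposition. The forward step must enolise 16 at C2, trap the enolate as silyl ketene acetal 17 and let it rearrange.

**16 to 14.** The acyl C–O bond is cut to give hydroxy acid 14. This is where the entropic cost of the 20-membered ring is paid, in a macrolactonisation, a reaction type with a long record for flexible rings of this size.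

**14 to 13, 11 and 12.** Acid 14 comes from ester 13 by hydrolysis. Cutting C4–C5 leads to aldehyde 11 and vinyl Grignard reagent 12, and the aldehyde comes from primary alcohol 10 by oxidation. The forward addition must take the aldehyde and spare the methyl ester, which low temperature should ensure.

**10 to 4 and 9.** The O–C1B bond is cut to give phenol 4 and aryl iodide 9, two fragments of similar size that each carry an arm. Cutting O–C1A instead would need ring B as a phenol, which costs extra steps. The forward copper-catalysed etherification has to cope with a carbon flanked by the chain and a methoxy group, so an iodide is used.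

**9 to 8, 5 and 6.** The C–I bond comes from electrophilic iodination of 8, steered by the two methoxy groups to the carbon that becomes C1B. The C14–C6B bond is cut to alkenol 5 and aryl bromide 6, joined by hydroboration and sp3–sp2 cross-coupling.

**4 to 3, 1 and 2.** The C1=C2 bond of cinnamate 3 is cut to aldehyde 1 and stabilised ylide 2. Hydrogenation of 3 gives the propanoate arm, whose carbonyl carbon is the one later lost.

## Alternatives that were turned down

**Alternative 1:** The O–C1A bond is cut and ring A is taken back to a cyclohexenone. The precursor A2, 3-chloro-5-[14-(2-hydroxy-3,5-dimethoxyphenyl)tetradecyl]cyclohex-2-en-1-one, carries the free ring B phenol at the end of the chain. With a carbonate base at high dilution, the phenoxide oxygen on C1B would add to the chlorine-bearing carbon (future C1A) and expel chloride. This closes the 20-membered ring as the vinylogous aryl ester A1, and dehydrogenation would then make ring A with its hydroxyl on C3A.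
- For: a β-chloroenone is a strong, unhindered electrophile, so the crowded phenoxide needs no metal. This is a real advantage over the copper-catalysed etherification of step 5. No carbon has to be excised afterwards.
- Against: the ring closure is an end-to-end substitution with the full entropic burden and no dedicated macrocyclisation method behind it. A2 needs a 5-substituted cyclohexane-1,3-dione built on the far end of the chain and chlorinated beside an electron-rich phenol. A1 must be aromatised oxidatively while ring B is the most oxidisable and most halogen-prone part of the molecule, and the vinylogous ester can still exchange its aryloxy group with a nucleophile, which would reopen the ring.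
- Comparison: step counts should be similar. The chosen route uses both rings already aromatic, needs no oxidation once the ether is in place, and forms its difficult bond inside a closed ring.

**Alternative 2:** Ring B is dismantled by cutting C1B–C6B and C3B–C4B. The precursor A4, methyl (E)-17-[3-benzyloxy-5-(2-oxopropoxy)phenyl]heptadec-2-enoate, has ring A already bearing the ether oxygen as an aryloxy ketone and a chain ending in an enoate. With an alkoxide base at high dilution, the α-aryloxy enolate should add to the enoate β-carbon (closing the 20-membered ring), and the methyl ketone enolate should then acylate on the ester. This gives the cyclohexane-1,3-dione A3 as a diastereomer mixture, to be aromatised.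
- For: the ether oxygen is installed by a simple phenol alkylation, so the hindered diaryl ether coupling is avoided altogether. On this point it is stronger than the chosen route. The macrocycle and ring B arise in one flask and the oxygenation pattern follows from the dione.
- Against: the ring-closing event is a conjugate addition to a β-alkyl enoate, which is slow and reversible. At high dilution under equilibrating base it competes with γ-deprotonation of the enoate, acylation in the wrong order and aldol condensation of the ketone. A3 also stands at an oxidation level from which loss of the ring A phenol leads to an aromatic ring as well, so the required dehydrogenation must outrun cleavage of the macrocyclic ether.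
- Comparison: it is more convergent on paper, but it puts two uncertain operations in sequence. The chosen route has one and keeps ring B aromatic throughout.

**Alternative 3:** C2A–C3A and C1A–C6A are cut and ring A is reduced to a cyclobutenone and an alkynyl ether. The precursor is A6, 3-[14-(2-ethynyloxy-3,5-dimethoxyphenyl)tetradecyl]cyclobut-2-en-1-one. Heating would open the cyclobutenone to a vinylketene, which adds across the ethynyl ether. Four-electron ring opening and six-electron ring closure then give A5, the ring B di-O-methyl ether of the target, with the C3A hydroxyl already free.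
- For: ring A, the ether pattern and the macrocycle form in one reagent-free thermal step, the regiochemistry is set by the polarisation of the alkynyl ether, and only a demethylation remains. In step economy after the key step it beats the chosen route, which needs four more steps.
- Against: an aryl ethynyl ether on the di-ortho-substituted, electron-rich C1B oxygen is laborious to make and thermally fragile. The cyclobutenone needs its own multi-step preparation at the chain end. Ring closure depends on a transient vinylketene reaching an alkyne twenty atoms away before it dimerises, at temperatures that also stress the alkynyl ether.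
- Comparison: the chosen route uses stable, conventional intermediates, and its C–C bond is formed between two ends already held in one ring.

Key step: step 10

Assumption: 3-hydroxy-5-methoxybenzaldehyde (1) is taken as a purchasable building block. The target is achiral, so every chiral intermediate is made and used as a racemate.

## Route

Step 1
Reactants: 1 3-hydroxy-5-methoxybenzaldehyde; 2 methyl (triphenylphosphoranylidene)acetate
Product: 3 methyl (E)-3-(3-hydroxy-5-methoxyphenyl)prop-2-enoate
Conditions: 2 (1.2 equiv), toluene, 90 °C
Reagents that add atoms: none
Why: Wittig olefination with a stabilised ylide should give the (E)-cinnamate and forms C1=C2; the ylide is too weakly basic to be stopped by the free phenol.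

Step 2
Reactants: 3 methyl (E)-3-(3-hydroxy-5-methoxyphenyl)prop-2-enoate
Product: 4 methyl 3-(3-hydroxy-5-methoxyphenyl)propanoate
Conditions: H2 (1 atm), Pd/C, EtOAc, rt
Reagents that add atoms: none
Why: Catalytic hydrogenation of a conjugated alkene; phenol, aryl methyl ether and ester are inert under these conditions.

Step 3
Reactants: 5 dec-9-en-1-ol; 6 1-bromo-3,5-dimethoxybenzene
Product: 8 10-(3,5-dimethoxyphenyl)decan-1-ol, via alkylborane 7 (not isolated)
Conditions: 9-BBN (2.2 equiv), THF, 0 °C to rt; then 6, Pd(dppf)Cl2 (5 mol%), aq. K3PO4, DMF, 60 °C
Reagents that add atoms: 9-borabicyclo[3.3.1]nonane, B1C2CCCC1CCC2 (its boron is carried in 7 only)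
Why: Anti-Markovnikov hydroboration of the terminal alkene followed by B-alkyl Suzuki–Miyaura coupling forms C14–C6B; excess borane is used because the hydroxyl can bind one equivalent as a borinate that hydrolyses on work-up, and the dppf ligand suppresses β-hydride elimination.

Step 4
Reactants: 8 10-(3,5-dimethoxyphenyl)decan-1-ol
Product: 9 10-(2-iodo-3,5-dimethoxyphenyl)decan-1-ol
Conditions: NIS (1.0 equiv), MeCN, 0 °C to rt, dark
Reagents that add atoms: N-iodosuccinimide, O=C1CCC(=O)N1I
Why: Electrophilic aromatic iodination; as is general for 5-alkylresorcinol dimethyl ethers, attack should occur para to one methoxy group and ortho to the chain (future C1B) and not at the more crowded carbon between the two methoxy groups, and one equivalent limits di-iodination.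

Step 5
Reactants: 4 methyl 3-(3-hydroxy-5-methoxyphenyl)propanoate; 9 10-(2-iodo-3,5-dimethoxyphenyl)decan-1-ol
Product: 10 methyl 3-[3-[2-(10-hydroxydecyl)-4,6-dimethoxyphenoxy]-5-methoxyphenyl]propanoate
Conditions: CuI (10 mol%), picolinic acid (20 mol%), K3PO4, DMSO, 90 °C
Reagents that add atoms: none
Why: Ullmann-type copper-catalysed C–O coupling forms O–C1B, with a ligand system suited to ortho-substituted partners; K3PO4 deprotonates only the phenol, so the aliphatic hydroxyl should not compete, and the iodide eases reaction at the di-ortho-substituted carbon.

Step 6
Reactants: 10 methyl 3-[3-[2-(10-hydroxydecyl)-4,6-dimethoxyphenoxy]-5-methoxyphenyl]propanoate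
Product: 11 methyl 3-[3-[2-(10-oxodecyl)-4,6-dimethoxyphenoxy]-5-methoxyphenyl]propanoate
Conditions: Dess–Martin periodinane, NaHCO3, CH2Cl2, 0 °C to rt
Reagents that add atoms: none
Why: Dess–Martin oxidation stops at the aldehyde and, buffered, should leave the electron-rich rings and the ester untouched.

Step 7
Reactants: 11 methyl 3-[3-[2-(10-oxodecyl)-4,6-dimethoxyphenoxy]-5-methoxyphenyl]propanoate; 12 vinylmagnesium bromide
Product: 13 methyl 3-[3-[2-(10-hydroxydodec-11-en-1-yl)-4,6-dimethoxyphenoxy]-5-methoxyphenyl]propanoate (racemic)
Conditions: CH2=CHMgBr (1.2 equiv), THF, −78 °C; aq. NH4Cl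
Reagents that add atoms: none
Why: Grignard addition forms C4–C5; at −78 °C the aldehyde reacts far faster than the methyl ester, and the new C5 stereocentre is formed without control because it becomes sp2 in step 10.

Step 8
Reactants: 13 methyl 3-[3-[2-(10-hydroxydodec-11-en-1-yl)-4,6-dimethoxyphenoxy]-5-methoxyphenyl]propanoate (racemic)
Product: 14 3-[3-[2-(10-hydroxydodec-11-en-1-yl)-4,6-dimethoxyphenoxy]-5-methoxyphenyl]propanoic acid (racemic)
Conditions: LiOH·H2O, THF/MeOH/H2O, rt; then 1 M HCl
Reagents that add atoms: lithium hydroxide, [Li+].[OH-] (supplies the carboxyl oxygen)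
Why: Saponification of an unhindered methyl ester; the allylic alcohol and the aryl ethers are stable to aqueous base.

Step 9
Reactants: 14 3-[3-[2-(10-hydroxydodec-11-en-1-yl)-4,6-dimethoxyphenoxy]-5-methoxyphenyl]propanoic acid (racemic)
Product: 16 20-membered allylic macrolactone with its ester oxygen on the vinyl-bearing C5 (tri-O-methyl; racemic), via mixed anhydride 15 (not isolated)
Conditions: 2,4,6-Cl3C6H2COCl, Et3N, THF, rt; then slow addition to DMAP, toluene, 80 °C (final about 1 mM)
Reagents that add atoms: 2,4,6-trichlorobenzoyl chloride, O=C(Cl)c1c(Cl)cc(Cl)cc1Cl (its acyl group is carried in 15 only)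
Why: Yamaguchi macrolactonisation: the mixed anhydride is acylated onto DMAP and attacked by the C5 hydroxyl; slow addition keeps the hydroxy acid dilute so that the nearly strain-free 20-membered ring should form in preference to oligomers.

Step 10
Reactants: 16 20-membered allylic macrolactone (tri-O-methyl; racemic)
Product: 19 20-membered carbocyclic (E)-alkenoic acid with the carboxyl on C2 and the alkene at C4=C5 (tri-O-methyl; racemic), via trimethylsilyl ketene acetal 17 (not isolated), via trimethylsilyl ester 18 (not isolated)
Conditions: KN(SiMe3)2 (1.5 equiv), Me3SiCl/Et3N (3 equiv, present from the start), THF–toluene, −78 °C, then warm to 80 °C; 1 M HCl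
Reagents that add atoms: chlorotrimethylsilane, C[Si](C)(C)Cl (its silyl group is carried in 17 and 18 only)
Why: KN(SiMe3)2 removes a proton from C2, the only carbonyl α-position, and the Me3SiCl already present silylates the enolate oxygen to give ketene acetal 17, which contains the array C2=C(OSi)–O–C5–C4=C3. On warming, a concerted suprafacial [3,3]-sigmatropic shift should form C2–C3, break O–C5 and move the double bond to C4=C5, giving silyl ester 18, which aqueous acid hydrolyses to 19. The closest known reaction type is the Ireland–Claisen rearrangement of medium-ring and macrocyclic allylic lactones with an exocyclic vinyl group, which turns lactones into carbocyclic acids; the 20-membered case extends it in ring size only. The carbocycle is closed by transposition and not by an end-to-end cyclisation: bond formation occurs within a six-membered pericyclic array (C2, carboxyl carbon, O, C5, C4, C3) bridged between C2 and C5 by the other 16 ring atoms, a bridge long enough to span a chair or a boat, and the ring exchanges its C(=O)–O unit for C3–C4 and stays 20-membered. The new C2 stereocentre is set by chirality transfer from C5 through this array, so racemic 16 gives racemic 19, and it is erased in step 13. The C4=C5 geometry is expected to be E (C6 pseudo-equatorial in a chair array) but is irrelevant because step 11 removes the alkene. The step needs O-silylation to outrun enolate decomposition (loss of the allylic alkoxide to a ketene, or Claisen condensation), which the internal Me3SiCl quench at −78 °C should secure; the rearrangement is unimolecular by construction, so no dilution is needed.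

Step 11
Reactants: 19 20-membered carbocyclic (E)-alkenoic acid (tri-O-methyl; racemic)
Product: 20 saturated 20-membered carbocyclic acid with the carboxyl on C2 (tri-O-methyl; racemic)
Conditions: H2 (1 atm), Pd/C, EtOAc, rt
Reagents that add atoms: none
Why: Catalytic hydrogenation of the disubstituted ring alkene; both alkene geometries converge on one product and no benzyl group is present to be lost.

Step 12
Reactants: 20 saturated 20-membered carbocyclic acid (tri-O-methyl; racemic)
Product: 21 N-hydroxyphthalimide ester of 20 (racemic)
Conditions: N-hydroxyphthalimide, i-PrN=C=N-i-Pr, DMAP (cat.), CH2Cl2, rt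
Reagents that add atoms: N-hydroxyphthalimide, O=C1c2ccccc2C(=O)N1O
Why: Steglich-type carbodiimide esterification converts the acid into a redox-active ester ready for single-electron reduction.

Step 13
Reactants: 21 N-hydroxyphthalimide ester of 20 (racemic)
Product: 22 tri-O-methyl ether of the target
Conditions: Ru(bpy)3Cl2·6H2O (1 mol%), Hantzsch ester (1.5 equiv), DMF, blue LEDs, rt
Reagents that add atoms: none
Why: Photoredox reductive decarboxylation: single-electron reduction of the ester, N–O fragmentation and loss of CO2 give the secondary C2 radical, which takes a hydrogen atom from the Hantzsch ester; the ring is saturated, so there is no radical acceptor within reach, and C2 becomes a methylene.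

Step 14
Reactants: 22 tri-O-methyl ether of the target
Product: 23 CNP0173380.0 (target)
Conditions: BBr3 (8 equiv), CH2Cl2, −78 °C to rt; MeOH, then H2O, under argon
Reagents that add atoms: none
Why: Lewis acid cleavage of the three aryl methyl ethers by bromide attack on the methyl carbons; the diaryl ether has no sp3 C–O bond to cleave, and air is excluded because free ring B is easily oxidised.

## Compound list

1 | 3-hydroxy-5-methoxybenzaldehyde | O=Cc1cc(O)cc(OC)c1 | starting material
2 | methyl (triphenylphosphoranylidene)acetate | COC(=O)C=P(c1ccccc1)(c1ccccc1)c1ccccc1 | starting material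
3 | methyl (E)-3-(3-hydroxy-5-methoxyphenyl)prop-2-enoate | COC(=O)/C=C/c1cc(O)cc(OC)c1 | intermediate
4 | methyl 3-(3-hydroxy-5-methoxyphenyl)propanoate | COC(=O)CCc1cc(O)cc(OC)c1 | intermediate
5 | dec-9-en-1-ol | OCCCCCCCCC=C | starting material
6 | 1-bromo-3,5-dimethoxybenzene | COc1cc(OC)cc(Br)c1 | starting material
7 | 9-(10-hydroxydecyl)-9-borabicyclo[3.3.1]nonane (formed in the flask) | OCCCCCCCCCCB1C2CCCC1CCC2 | intermediate
8 | 10-(3,5-dimethoxyphenyl)decan-1-ol | COc1cc(OC)cc(CCCCCCCCCCO)c1 | intermediate
9 | 10-(2-iodo-3,5-dimethoxyphenyl)decan-1-ol | COc1cc(OC)c(I)c(CCCCCCCCCCO)c1 | intermediate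
10 | methyl 3-[3-[2-(10-hydroxydecyl)-4,6-dimethoxyphenoxy]-5-methoxyphenyl]propanoate | COC(=O)CCc1cc(OC)cc(c1)Oc1c(OC)cc(OC)cc1CCCCCCCCCCO | intermediate
11 | methyl 3-[3-[2-(10-oxodecyl)-4,6-dimethoxyphenoxy]-5-methoxyphenyl]propanoate | COC(=O)CCc1cc(OC)cc(c1)Oc1c(OC)cc(OC)cc1CCCCCCCCCC=O | intermediate
12 | vinylmagnesium bromide | C=C[Mg]Br | starting material
13 | methyl 3-[3-[2-(10-hydroxydodec-11-en-1-yl)-4,6-dimethoxyphenoxy]-5-methoxyphenyl]propanoate (racemic) | COC(=O)CCc1cc(OC)cc(c1)Oc1c(OC)cc(OC)cc1CCCCCCCCCC(O)C=C | intermediate
14 | 3-[3-[2-(10-hydroxydodec-11-en-1-yl)-4,6-dimethoxyphenoxy]-5-methoxyphenyl]propanoic acid (racemic) | OC(=O)CCc1cc(OC)cc(c1)Oc1c(OC)cc(OC)cc1CCCCCCCCCC(O)C=C | intermediate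
15 | mixed anhydride of 14 with 2,4,6-trichlorobenzoic acid (racemic; formed in the flask) | O=C(CCc1cc(OC)cc(c1)Oc1c(OC)cc(OC)cc1CCCCCCCCCC(O)C=C)OC(=O)c1c(Cl)cc(Cl)cc1Cl | intermediate
16 | 20-membered allylic macrolactone, ester oxygen on the vinyl-bearing C5, ring A methyl ether and ring B dimethyl ether (racemic) | O=C1CCc2cc(OC)cc(c2)Oc2c(OC)cc(OC)cc2CCCCCCCCCC(C=C)O1 | intermediate
17 | trimethylsilyl ketene acetal of 16 (racemic; ketene acetal geometry not defined; formed in the flask) | C[Si](C)(C)OC1=CCc2cc(OC)cc(c2)Oc2c(OC)cc(OC)cc2CCCCCCCCCC(C=C)O1 | intermediate
18 | trimethylsilyl ester of 19 (racemic; formed in the flask) | C[Si](C)(C)OC(=O)C1Cc2cc(OC)cc(c2)Oc2c(OC)cc(OC)cc2CCCCCCCCC/C=C/C1 | intermediate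
19 | 20-membered carbocyclic (E)-alkenoic acid, carboxyl on C2, alkene C4=C5, tri-O-methyl (racemic) | OC(=O)C1Cc2cc(OC)cc(c2)Oc2c(OC)cc(OC)cc2CCCCCCCCC/C=C/C1 | intermediate
20 | saturated 20-membered carbocyclic acid, carboxyl on C2, tri-O-methyl (racemic) | OC(=O)C1Cc2cc(OC)cc(c2)Oc2c(OC)cc(OC)cc2CCCCCCCCCCCC1 | intermediate
21 | N-hydroxyphthalimide ester of 20 (racemic) | O=C(ON1C(=O)c2ccccc2C1=O)C1Cc2cc(OC)cc(c2)Oc2c(OC)cc(OC)cc2CCCCCCCCCCCC1 | intermediate
22 | tri-O-methyl ether of the target | COc1cc2cc(c1)Oc1c(OC)cc(OC)cc1CCCCCCCCCCCCCC2 | intermediate
23 | CNP0173380.0 | Oc1cc2cc(c1)Oc1c(O)cc(O)cc1CCCCCCCCCCCCCC2 | target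

## Step count and risks

Total step count: 14. Longest linear sequence: 12 steps (steps 3–14 from 5 and 6; the branch from 1 through steps 1, 2 and 5–14 is equally long).

**Step 10 (key step).** The most likely failure is decomposition of the enolate before silylation (loss of the allylic alkoxide to a ketene, or condensation). The second is a rearrangement that stalls because the 16-atom bridge does not fold to bring C2 within bonding distance of C3, so that work-up returns 16 by hydrolysis of the ketene acetal. The fallback forms the same ring by alkene metathesis at C4=C5 and sets out from aldehyde 11.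
- Methylenation of 11 with Ph3P=CH2 in THF should give methyl 3-[3-[2-(undec-10-en-1-yl)-4,6-dimethoxyphenoxy]-5-methoxyphenyl]propanoate F1.
- Deprotonation with LiN(i-Pr)2 at −78 °C and alkylation with allyl bromide should give methyl 2-[3-[2-(undec-10-en-1-yl)-4,6-dimethoxyphenoxy]-5-methoxybenzyl]pent-4-enoate F2 (racemic).
- Ring-closing metathesis with the second-generation Grubbs catalyst in dilute CH2Cl2 at 40 °C should give the 20-membered cycloalkene methyl ester F3 as an E/Z mixture.
- Hydrogenation over Pd/C should give the saturated macrocyclic methyl ester F4, and LiOH hydrolysis returns the route to acid 20.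

**Step 5.** The di-ortho-substituted, electron-rich iodide may react too slowly with copper, so that reductive loss of iodine and recovery of phenol 4 dominate. The fallback makes the ether on an aldehyde-activated ring and attaches the chain afterwards. It sets out from phenol 4.
- Coupling of 4 with commercial 2-bromo-3,5-dimethoxybenzaldehyde F5 (CuI, N,N-dimethylglycine, Cs2CO3, dioxane, 90 °C), where the ortho formyl group activates the halide, should give methyl 3-[3-(2-formyl-4,6-dimethoxyphenoxy)-5-methoxyphenyl]propanoate F6.
- (9-Hydroxynonyl)triphenylphosphonium bromide F7, made from 9-bromononan-1-ol and PPh3, is converted with two equivalents of NaN(SiMe3)2 into its ylide. Wittig reaction with F6 at −78 °C should give methyl 3-[3-[2-[(Z)-10-hydroxydec-1-en-1-yl]-4,6-dimethoxyphenoxy]-5-methoxyphenyl]propanoate F8.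
- Hydrogenation over Pd/C returns the route to 10.

**Step 9.** Intermolecular acylation may compete with ring closure and give the dimeric lactone and oligomers, and acyl transfer to the secondary allylic hydroxyl may be slow. The fallback activates the alcohol instead of the acid: Mitsunobu cyclisation of 14 (PPh3, diisopropyl azodicarboxylate, dilute toluene, slow addition) makes the carboxylate displace the activated C5 oxygen and returns the route to 16. The inversion at C5 does not matter in a racemate. No new compound is made.

**Step 3.** The free hydroxyl may consume borane and leave the hydroboration incomplete, or the alkylborane may transfer slowly and be lost by protodeboronation. The fallback changes the coupling. Sonogashira reaction of 6 with dec-9-yn-1-ol (Pd(PPh3)2Cl2, CuI, Et3N, 70 °C) should give 10-(3,5-dimethoxyphenyl)dec-9-yn-1-ol F9, and hydrogenation over Pd/C returns the route to 8.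

## Further compounds

F1 | step 10 | methyl 3-[3-[2-(undec-10-en-1-yl)-4,6-dimethoxyphenoxy]-5-methoxyphenyl]propanoate | COC(=O)CCc1cc(OC)cc(c1)Oc1c(OC)cc(OC)cc1CCCCCCCCCC=C
F2 | step 10 | methyl 2-[3-[2-(undec-10-en-1-yl)-4,6-dimethoxyphenoxy]-5-methoxybenzyl]pent-4-enoate (racemic) | COC(=O)C(CC=C)Cc1cc(OC)cc(c1)Oc1c(OC)cc(OC)cc1CCCCCCCCCC=C
F3 | step 10 | 20-membered cycloalkene methyl ester, ester on C2, alkene C4=C5 (E/Z mixture; racemic) | COC(=O)C1Cc2cc(OC)cc(c2)Oc2c(OC)cc(OC)cc2CCCCCCCCCC=CC1
F4 | step 10 | saturated 20-membered carbocyclic methyl ester, ester on C2 (racemic) | COC(=O)C1Cc2cc(OC)cc(c2)Oc2c(OC)cc(OC)cc2CCCCCCCCCCCC1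
F5 | step 5 | 2-bromo-3,5-dimethoxybenzaldehyde | O=Cc1cc(OC)cc(OC)c1Br
F6 | step 5 | methyl 3-[3-(2-formyl-4,6-dimethoxyphenoxy)-5-methoxyphenyl]propanoate | COC(=O)CCc1cc(OC)cc(c1)Oc1c(OC)cc(OC)cc1C=O
F7 | step 5 | (9-hydroxynonyl)triphenylphosphonium bromide | OCCCCCCCCC[P+](c1ccccc1)(c1ccccc1)c1ccccc1.[Br-]
F8 | step 5 | methyl 3-[3-[2-[(Z)-10-hydroxydec-1-en-1-yl]-4,6-dimethoxyphenoxy]-5-methoxyphenyl]propanoate | COC(=O)CCc1cc(OC)cc(c1)Oc1c(OC)cc(OC)cc1/C=C\CCCCCCCCO
F0 | step 9 | none | none
F9 | step 3 | 10-(3,5-dimethoxyphenyl)dec-9-yn-1-ol | COc1cc(OC)cc(C#CCCCCCCCCO)c1
A1 | alternative 1 | macrocyclic 3-aryloxy-5-alkylcyclohex-2-enone, ring B dimethyl ether (racemic) | O=C1C=C2CC(C1)CCCCCCCCCCCCCCc1cc(OC)cc(OC)c1O2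
A2 | alternative 1 | 3-chloro-5-[14-(2-hydroxy-3,5-dimethoxyphenyl)tetradecyl]cyclohex-2-en-1-one (racemic) | O=C1C=C(Cl)CC(C1)CCCCCCCCCCCCCCc1cc(OC)cc(OC)c1O
A3 | alternative 2 | macrocyclic 4-aryloxy-5-alkylcyclohexane-1,3-dione, ring A benzyl ether (diastereomer mixture) | O=C1CC(=O)CC3CCCCCCCCCCCCCCc2cc(OCc4ccccc4)cc(c2)OC13
A4 | alternative 2 | methyl (E)-17-[3-benzyloxy-5-(2-oxopropoxy)phenyl]heptadec-2-enoate | CC(=O)COc1cc(OCc2ccccc2)cc(CCCCCCCCCCCCCC/C=C/C(=O)OC)c1
A5 | alternative 3 | ring B di-O-methyl ether of the target | Oc1cc2cc(c1)Oc1c(OC)cc(OC)cc1CCCCCCCCCCCCCC2
A6 | alternative 3 | 3-[14-(2-ethynyloxy-3,5-dimethoxyphenyl)tetradecyl]cyclobut-2-en-1-one | O=C1C=C(CCCCCCCCCCCCCCc2cc(OC)cc(OC)c2OC#C)C1
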